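**Retrosynthetic overview** (lines follow the order in which the bonds are made; read upward for the retrosynthetic direction)
1. C9–O, C11–O, C8–C12 and C15–O bonds ⇐ all-cis C20 acid 1 + 2 O2: the 1,2-dioxolane (ring A) and the cyclopentane (ring B) close together in one cyclooxygenase turnover, giving bicyclic endoperoxide 2.
2. The O–O bond of ring A is then given up (2 → 3 → 4): hydroperoxide reduction and endoperoxide-to-β-hydroxy-ketone isomerisation leave ring B as the 9-oxo-11α-hydroxy cyclopentane carrying all four stereocentres of the target.
3. C1(=O)–O15 ⇐ hydroxy acid 4 through thioester 5: the 13-membered lactone (ring C) is formed last, giving 6.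
4. C11 O–acetyl ⇐ 6 + Ac2O: target 7.

Assumption: the target is taken as prostaglandin E3 1,15-lactone 11-acetate (8R,11R,12R,15S; 5Z,13E,17Z), EPA free acid is bought as such, and enzyme preparations (ram seminal vesicle microsomes, immobilised lipase) are treated as purchasable catalysts and are not numbered.

**Step 1**
Reactants: 1 (5Z,8Z,11Z,14Z,17Z)-icosa-5,8,11,14,17-pentaenoic acid (EPA)
Product: 4 prostaglandin E3 (PGE3), via prostaglandin G3 2 (not isolated), via prostaglandin H3 3 (not isolated)
Conditions: ram seminal vesicle microsomes (ovine prostaglandin H synthase 1 with its glutathione-dependent PGE isomerase; heme enzyme), hematin C34H33FeN4O5 (trivalent iron, 1 µM), glutathione (2 mM), hydroquinone (1.1 equiv), O2 (air sparge), 0.1 M Tris–HCl pH 8.0, 1 added in EtOH in portions to 0.5 mM, 37 °C, 45 min; citric acid to pH 3.5, EtOAc, SiO2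
Reagents that add atoms: dioxygen, O=O
Why: Enzymatic cyclooxygenase bis-dioxygenation (radical peroxidation cascade), followed by peroxidase reduction and a Kornblum–DeLaMare-type endoperoxide isomerisation, is the known biosynthetic conversion of this acid: the tyrosyl radical removes the 13-pro-S hydrogen, O2 is captured at C11, and two successive 5-exo radical closures (peroxyl onto C9, then C8 onto C12) inside the chiral substrate channel close the dioxolane and the cyclopentane in one turnover with the 9α,11α-peroxide, the 8α chain and the 12β chain (8R, 11R, 12R); a second O2 enters the C13–C15 allyl radical at C15 on the face that gives 15S and the trans C13=C14 bond; hydroquinone reduces the 15-hydroperoxide at the peroxidase site; and the isomerase removes H-9 so that the O–O bond opens to the 9-ketone and the 11α-alcohol without touching C8, C11, C12 or C15.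

**Step 2**
Reactants: 4 prostaglandin E3 (PGE3)
Product: 6 prostaglandin E3 1,15-lactone, via PGE3 2-pyridyl thioester 5 (not isolated)
Conditions: 2,2'-dipyridyl disulfide (1.5 equiv), PPh3 (1.5 equiv), degassed toluene, 25 °C, 12 h; then syringe pump into toluene at 80 °C (final 2 mM), 12 h, Ar, dark
Reagents that add atoms: none
Why: Corey–Nicolaou double-activation macrolactonisation (redox condensation to the 2-pyridinethiol ester, then ring closure under high dilution) works under neutral conditions that the β-hydroxy ketone tolerates; the hydroxyl proton is relayed to the pyridine nitrogen so that O15 attacks the thioester in a hydrogen-bonded template, the unhindered allylic 15-OH closing a 13-membered ring is expected to win over the hindered 11-OH that would have to close a strained bridged 11-membered ring, and C15 keeps its configuration because only the acyl–oxygen bond is formed.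

**Step 3**
Reactants: 6 prostaglandin E3 1,15-lactone
Product: 7 prostaglandin E3 1,15-lactone 11-acetate (target)
Conditions: Ac2O (3 equiv), pyridine (6 equiv), CH2Cl2, 0 °C, 3 h; cold aq. NH4Cl, rapid SiO2 filtration
Reagents that add atoms: acetic anhydride, CC(=O)OC(C)=O
Why: Pyridine-mediated O-acetylation (nucleophilic acyl substitution) of the only remaining hydroxyl leaves the C11–O bond and hence the 11R configuration untouched, and the low temperature with no base stronger than pyridine keeps the β-acetoxy ketone from E1cB loss of acetic acid and C8 from epimerising.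

**Compound list**
1 | (5Z,8Z,11Z,14Z,17Z)-icosa-5,8,11,14,17-pentaenoic acid (EPA) | CC/C=C\C/C=C\C/C=C\C/C=C\C/C=C\CCCC(=O)O | starting material
2 | prostaglandin G3: (5Z,13E,17Z)-9α,11α-epidioxy-15S-hydroperoxyprosta-5,13,17-trienoic acid (2,3-dioxabicyclo[2.2.1]heptane core, 8α and 12β chains) | CC/C=C\C[C@H](OO)/C=C/[C@H]1[C@H]2C[C@H](OO2)[C@@H]1C/C=C\CCCC(=O)O | intermediate
3 | prostaglandin H3: (5Z,13E,17Z)-9α,11α-epidioxy-15S-hydroxyprosta-5,13,17-trienoic acid | CC/C=C\C[C@H](O)/C=C/[C@H]1[C@H]2C[C@H](OO2)[C@@H]1C/C=C\CCCC(=O)O | intermediate
4 | prostaglandin E3: (5Z,13E,17Z)-11α,15S-dihydroxy-9-oxoprosta-5,13,17-trienoic acid (8R,11R,12R,15S) | CC/C=C\C[C@H](O)/C=C/[C@H]1[C@H](O)CC(=O)[C@@H]1C/C=C\CCCC(=O)O | intermediate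
5 | S-(pyridin-2-yl) thioester of prostaglandin E3 (8R,11R,12R,15S) | CC/C=C\C[C@H](O)/C=C/[C@H]1[C@H](O)CC(=O)[C@@H]1C/C=C\CCCC(=O)Sc1ccccn1 | intermediate
6 | prostaglandin E3 1,15-lactone: 13-membered lactone between C1 and O15, free 11α-OH, 9-ketone (8R,11R,12R,15S; 5Z,13E,17Z) | CC/C=C\C[C@H]1/C=C/[C@H]2[C@H](O)CC(=O)[C@@H]2C/C=C\CCCC(=O)O1 | intermediate
7 | prostaglandin E3 1,15-lactone 11-acetate (8R,11R,12R,15S; 5Z,13E,17Z) | CC/C=C\C[C@H]1/C=C/[C@H]2[C@H](OC(C)=O)CC(=O)[C@@H]2C/C=C\CCCC(=O)O1 | target

**Total step count:** 3. **Longest linear sequence:** 3.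

**Steps most likely to fail**

Step 1. EPA is turned over more slowly than arachidonic acid, the enzyme inactivates itself during turnover, and the endoperoxide can partition to PGD3, PGF3α and chain-cleaved hydroxy acids. The expected yield is therefore modest, roughly 15–30 %, with chromatographic separation from PGD3. The fallback sets out from 1 and comes back at 4. The oxygenation is run with purified ovine cyclooxygenase 1 or recombinant human cyclooxygenase 2 without glutathione, so that no isomerase acts. Endoperoxide 3 is quenched in the same flask with SnCl2 (divalent tin) in EtOH at 0 °C, which reduces the O–O bond cleanly to the robust triol prostaglandin F3α F1. N-(Trimethylsilyl)diethylamine in acetone at −45 °C silylates O11, O15 and the carboxyl group while the hindered 9α-hydroxyl stays free, giving PGF3α 11,15-bis(trimethylsilyl) ether trimethylsilyl ester F2. Dess–Martin periodinane with pyridine in CH2Cl2 at 0 °C oxidises C9–OH to PGE3 11,15-bis(trimethylsilyl) ether trimethylsilyl ester F3. AcOH/H2O/THF at 25 °C removes the three silyl groups and delivers 4. This removes the dependence on the isomerase, not the dependence on cyclooxygenase turnover of EPA.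

Step 2. The free 11-OH can close the 1,11-lactone, diolides can form, and the β-hydroxy ketone can dehydrate on heating. If only the thermal dehydration is the problem, the thioester can instead be closed at 25 °C with AgOSO2CF3. The fallback sets out from 4 and comes back at 7. The order of the last two bond formations is reversed so that only one hydroxyl is free when the ring is closed. Immobilised Candida antarctica lipase B with vinyl acetate in tert-butyl methyl ether at 30 °C is expected to acylate the ring 11-hydroxyl, because the allylic 15-hydroxyl between two large groups is a poor lipase substrate, and gives PGE3 11-acetate F4. 2,2'-Dipyridyl disulfide and PPh3 in toluene at 25 °C convert it into PGE3 11-acetate 2-pyridyl thioester F5, which on high-dilution heating at 80 °C can only close onto O15 and gives 7 directly.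

Step 3. The product is a β-acetoxy cyclopentanone and can lose acetic acid to the cross-conjugated enone (the PGA3 lactone) or epimerise at C8 under the acylation conditions. The fallback sets out from 6 and comes back at 7. The ketone is taken out of play while the ester is made. LiBH(sec-C4H9)3 in THF at −78 °C reduces C9=O from the β face to prostaglandin F3α 1,15-lactone F6; the C9 configuration is of no consequence because this centre is re-oxidised. Ac2O/pyridine at −20 °C acetylates the more accessible 11-hydroxyl, the 9α-hydroxyl being shielded by the cis alpha chain, to prostaglandin F3α 1,15-lactone 11-acetate F7. Dess–Martin periodinane with NaHCO3 in CH2Cl2 at 0 °C oxidises C9–OH under non-basic conditions to 7.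

**Further compounds**
F1 | step 1 | prostaglandin F3α: (5Z,13E,17Z)-9α,11α,15S-trihydroxyprosta-5,13,17-trienoic acid | CC/C=C\C[C@H](O)/C=C/[C@H]1[C@H](O)C[C@H](O)[C@@H]1C/C=C\CCCC(=O)O
F2 | step 1 | PGF3α 11,15-bis(trimethylsilyl) ether trimethylsilyl ester (9α-OH free) | CC/C=C\C[C@H](O[Si](C)(C)C)/C=C/[C@H]1[C@H](O[Si](C)(C)C)C[C@H](O)[C@@H]1C/C=C\CCCC(=O)O[Si](C)(C)C
F3 | step 1 | PGE3 11,15-bis(trimethylsilyl) ether trimethylsilyl ester | CC/C=C\C[C@H](O[Si](C)(C)C)/C=C/[C@H]1[C@H](O[Si](C)(C)C)CC(=O)[C@@H]1C/C=C\CCCC(=O)O[Si](C)(C)C
F4 | step 2 | PGE3 11-acetate (free 15S-OH and free acid) | CC/C=C\C[C@H](O)/C=C/[C@H]1[C@H](OC(C)=O)CC(=O)[C@@H]1C/C=C\CCCC(=O)O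
F5 | step 2 | PGE3 11-acetate 2-pyridyl thioester | CC/C=C\C[C@H](O)/C=C/[C@H]1[C@H](OC(C)=O)CC(=O)[C@@H]1C/C=C\CCCC(=O)Sc1ccccn1
F6 | step 3 | prostaglandin F3α 1,15-lactone (9α,11α-diol) | CC/C=C\C[C@H]1/C=C/[C@H]2[C@H](O)C[C@H](O)[C@@H]2C/C=C\CCCC(=O)O1
F7 | step 3 | prostaglandin F3α 1,15-lactone 11-acetate (9α-OH free) | CC/C=C\C[C@H]1/C=C/[C@H]2[C@H](OC(C)=O)C[C@H](O)[C@@H]2C/C=C\CCCC(=O)O1
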